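The readings come from a simulation from invented constants, noise included.

Count every species by the substrate in it, a homo dimer as two, and the six amounts add up to the charge at every time. The homo dimer step runs one way, so what enters it stays out of the target.

| setting | noon | flask |
|---|---|---|
| substrate | 0.012 M | 0.012 M |
| remark | the very flask that is asked about, followed so far |  |
| time |  | 5.0 h |

noon run (percent of the substrate charged)

| time / min | target / % | substrate / % |
|---|---|---|
| 1.33 | 17.9 | 70.7 |
| 3.00 | 25.3 | 47.7 |
| 8.00 | 23.2 | 17.5 |
| 20.0 | 7.5 | 2.8 |
| 50.0 | 2.2 | 1.2 |
| 120 | 0 | 0 |

(readings scatter by 1 percentage point)

1. time, not beyond 5.0 h, at which the flask holds most target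
2. the amount of target, in percent of the substrate charged, at that time

- a species is counted by the substrate in it: one homo dimer counts as two
- the numbers in the tables scatter with a standard deviation of 1 percentage point
- steps thought possible: substrate <-> target; target <-> isomer of the product A; isomer of the product A <-> substrate; 2 substrate -> homo dimer; target -> over-reaction product; target <-> isomer of the product B

The bench rule for the noon run, this same flask followed so far, is to read one constant off a log plot of substrate and call the loss pseudo-first-order. Try it. Up to 1.33 min you read k_early = 0.261 /min, but from 3.00 min to 8.00 min you read k_late = 0.201 /min, which is lower. So the constant read here falls as substrate falls, as a second-order loss of substrate would make it, though target returning to substrate may account for part of that drop.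

Put the read constant as k = k_f + s·x, with x the substrate as a fraction of the charge, through the mean level of each span. My reckoning gives s = 0.114 /min and k_f = 0.163 /min. Read so, with the scatter of the readings in it, the two terms are equal at c× = 0.0172 M, the crossover concentration, the substrate level where second-order loss matches first-order loss. This flask's charge is 0.698 of c×. Integrating, with r the charge over c× and with substrate lost by the first-order term taken as never coming back, my estimate of the share of the charge going to homo dimer is 1 − ln(1 + r)/r, here 24.1 %.

The forecast gives 27.5 % at 0.075 h, from a rise-and-fall curve through the early points, and says the faster early fall of substrate “fits some second-order dimer loss”.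

The flask peaks at 28.5 % after 0.0774 h, and by then it holds 14.3 % of homo dimer.

    substrate ⇌ target (K = 10.0, k = 0.180 /min)
    target ⇌ isomer of the product A (K = 0.440, k = 0.0370 /min)
    isomer of the product A ⇌ substrate (k = 0.00350 /min)
    2 substrate → homo dimer (k = 3.30 /M/min)
    target → over-reaction product (k = 0.0680 /min)
    target ⇌ isomer of the product B (K = 24.0, k = 0.110 /min)

This flask's homo dimer ends at 16.7 %, under the estimated 24.1 %. Now use c× on the neighbour charged with 0.048 M, which stands 2.79 times above it. The same formula gives 52.3 %. That neighbour ends with 41.6 % of homo dimer, and its target peaks at 21.8 %, lower than this flask's.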